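Readings and results were computed for an exercise; scatter was added.

The noon run held 1.6 M of reagent and the new flask holds 2.40 M, on the same charge of substrate, so I began with noon's readings and asked what the extra reagent changes.

| flask | substrate | reagent | remark | time |
|---|---|---|---|---|
| noon | 2 M | 1.6 M | run made earlier |  |
| flask | 2.0 M | 2.40 M |  | 15 d |

noon run (percent of the substrate charged)

| time / d | target / % | side product / % |
|---|---|---|
| 3.00 | 5.6 | 4.3 |
| 6.00 | 7.3 | 7.6 |
| 10.0 | 6.4 | 8.8 |
| 12.0 | 5.5 | 9.4 |
| 15.0 | 5.8 | 10.3 |

(each reading ± 0.5 percentage points)

* share of target in target plus side product at 10 h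
* share of target in target plus side product at 15 d

- in percentages every species weighs as the substrate in it: one homo dimer counts as two
- the analysis behind the earlier runs scatters by 0.5 percentage points, standard deviation
- reactions considered so far: 2 substrate -> homo dimer; reagent + target -> over-reaction product; intermediate B -> side product; substrate + reagent <-> intermediate A; intermediate A -> intermediate B; reagent + intermediate A -> target; intermediate B <-> intermediate C

Reagent + intermediate A gives target, while intermediate A passes to side product through intermediate B without reagent. I therefore took the odds of target over side product (a selectivity factor) to grow in step with c reagent. Noon read odds of 1.30 at 3.00 d and 0.961 at 6.00 d. Scaled to the flask, the first gave 1.95, a share of 66.1%, but that belongs to 3.00 d, not 10 h. So I went round again: the two readings fall as time to the power 0.439, and following that back to 10 h gave the early odds per molar of reagent, 1.94 L mol⁻¹. For the flask that meant odds of 4.65, a share of 82.3%. The weak link was that power, read from two points that each scatter by 0.5 percentage points. For 15 d I kept noon's reading, 36.0%.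

The forecast said 85% (72% to 95%), above my share, and 35% (28% to 42%) late, since “production and over-reaction both scale with reagent”.

The flask gave 87.2% and 36.8%, both inside the forecast's ranges.

    2 substrate → homo dimer (k = 0.0170 L mol⁻¹ h⁻¹)
    reagent + target → over-reaction product (k = 0.00340 L mol⁻¹ h⁻¹)
    intermediate B → side product (k = 0.0780 h⁻¹)
    substrate + reagent ⇌ intermediate A (K = 0.540 L mol⁻¹, k = 0.0590 L mol⁻¹ h⁻¹)
    intermediate A → intermediate B (k = 0.00590 h⁻¹)
    reagent + intermediate A → target (k = 0.00590 L mol⁻¹ h⁻¹)
    intermediate B ⇌ intermediate C (K = 27.0, k = 0.0150 h⁻¹)

In this flask intermediate A fell back 6.1 times faster than it went on at 0.0809 d, and of the two onward steps the one to target, taken with c reagent as charged, ran 2.40 times the one to intermediate B, a ratio that grows with c reagent as my odds assumed. The flask's own odds per molar of reagent at 10 h came to 2.83 L mol⁻¹, higher than my 1.94 L mol⁻¹, so the weak link gave way: these odds need a power near 0.632, not 0.439. Taken from this flask, and so no test of that power, they give 73.1% at the same time for the neighbour flask with 0.96 M of reagent, which stood at 73.1%.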